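**Retrosynthetic overview**
1. Kanzonol I (25) ⇐ its 4'-tosylate 24 ⇐ (key step) alkyne 23: ring D, the 2,2-dimethyl-2H-pyran fused to ring B at O2'/C3', is cut between its gem-dimethyl carbon C2'' and its olefinic carbon C3''.
2. Enabling feature: C2'' is bound to O2' and two methyl groups, so it is the methine carbon of an O2'-isopropyl ether minus hydride, and C3''=C4'' on C3' is an ethynyl group plus hydride. The methine C–H sits 1,5 to C4'', so one internal hydride shift and C2''–C3'' closure turn "protecting group + alkyne" into ring D.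
3. 23 ⇐ aryl iodide 21 (Sonogashira) ⇐ diol 20 (ring C by Mitsunobu O1–C2 closure) ⇐ Evans benzylation of imide 16 with benzyl bromide 8 (C3–C4 bond and the 3R stereocentre).
4. 8 ⇐ 2-hydroxy-4,6-dimethoxybenzaldehyde (1) by O-prenylation and para-Claisen–Cope relay of the prenyl group to C6; 16 ⇐ 2-iodoresorcinol (9) by mono-tosylation, ortho-formylation, O-isopropylation and one-carbon homologation.
5. Ring order: rings A and B come from 1 and 9; ring C is closed in step 15 and ring D in step 17.

Key step: step 17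

Remark: isoflavan numbering is used (ring C O1–C4, ring A C5–C8a, ring B primed); the atoms of ring D are written O1'', C2'', C3'', C4''; the stereodescriptor read from the SMILES is 3R.

**Route**

Step 1
Reactants: 1 2-hydroxy-4,6-dimethoxybenzaldehyde
Product: 2 2,4-dimethoxy-6-[(3-methylbut-2-en-1-yl)oxy]benzaldehyde
Conditions: prenyl bromide, K2CO3, DMF, 50 °C
Reagents that add atoms: 1-bromo-3-methylbut-2-ene (prenyl bromide), CC(C)=CCBr
Why: Williamson O-alkylation (SN2) of the chelated phenol with the allylic bromide puts the prenyl group on oxygen as the handle for the rearrangement.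

Step 2
Reactants: 2 2,4-dimethoxy-6-[(3-methylbut-2-en-1-yl)oxy]benzaldehyde
Product: 5 6-hydroxy-2,4-dimethoxy-3-(3-methylbut-2-en-1-yl)benzaldehyde, via ortho-dienone 3 (not isolated), via para-dienone 4 (not isolated)
Conditions: PhNEt2, 200 °C, sealed tube
Reagents that add atoms: none
Why: Aromatic para-Claisen rearrangement, in which a [3,3] shift to the ortho carbon gives dienone 3 with a reverse-prenyl group, a Cope [3,3] shift relays it as a normal prenyl group to the para carbon between the two methoxy groups (4), and enolisation gives 5, as is known for prenyl ethers of protected acylphloroglucinols.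

Step 3
Reactants: 5 6-hydroxy-2,4-dimethoxy-3-(3-methylbut-2-en-1-yl)benzaldehyde
Product: 6 2,4-dimethoxy-3-(3-methylbut-2-en-1-yl)-6-[(triisopropylsilyl)oxy]benzaldehyde
Conditions: TIPSOTf, 2,6-lutidine, CH2Cl2, 0 °C
Reagents that add atoms: triisopropylsilyl trifluoromethanesulfonate, CC(C)[Si](OS(=O)(=O)C(F)(F)F)(C(C)C)C(C)C
Why: Silylation of the phenol with the silyl triflate gives a bulky silyl ether that resists O-to-O silyl migration in the next step and survives enolate and hydride reagents.

Step 4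
Reactants: 6 2,4-dimethoxy-3-(3-methylbut-2-en-1-yl)-6-[(triisopropylsilyl)oxy]benzaldehyde
Product: 7 {2,4-dimethoxy-3-(3-methylbut-2-en-1-yl)-6-[(triisopropylsilyl)oxy]phenyl}methanol
Conditions: NaBH4, MeOH/THF, 0 °C
Reagents that add atoms: none
Why: Borohydride reduction of the aldehyde to the benzylic alcohol leaves the alkene and the silyl ether untouched.

Step 5
Reactants: 7 {2,4-dimethoxy-3-(3-methylbut-2-en-1-yl)-6-[(triisopropylsilyl)oxy]phenyl}methanol
Product: 8 [2-(bromomethyl)-3,5-dimethoxy-4-(3-methylbut-2-en-1-yl)phenoxy]triisopropylsilane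
Conditions: CBr4, PPh3, CH2Cl2, 0 °C; used at once
Reagents that add atoms: carbon tetrabromide, BrC(Br)(Br)Br
Why: The Appel reaction converts the benzylic alcohol into the bromide under neutral conditions, which suits this acid-labile, electron-rich benzylic system.

Step 6
Reactants: 9 2-iodobenzene-1,3-diol (2-iodoresorcinol)
Product: 10 3-hydroxy-2-iodophenyl 4-methylbenzenesulfonate
Conditions: TsCl (1 equiv), Et3N, CH2Cl2, 0 °C
Reagents that add atoms: 4-methylbenzenesulfonyl chloride, Cc1ccc(cc1)S(Cl)(=O)=O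
Why: Mono-sulfonylation of one of two equivalent phenols (the first tosylate lowers the nucleophilicity of the second) installs an O4' group that has no α-hydrogen and a poorly nucleophilic oxygen, as the key step requires.

Step 7
Reactants: 10 3-hydroxy-2-iodophenyl 4-methylbenzenesulfonate
Product: 11 4-formyl-3-hydroxy-2-iodophenyl 4-methylbenzenesulfonate
Conditions: MgCl2, Et3N, (CH2O)n, MeCN, reflux
Reagents that add atoms: paraformaldehyde (as formaldehyde), C=O
Why: Casnati–Skattebøl ortho-formylation, in which the magnesium phenoxide delivers formaldehyde to the only free ortho carbon and a second formaldehyde oxidises the benzylic alkoxide by hydride transfer, so the regiochemistry is unambiguous.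

Step 8
Reactants: 11 4-formyl-3-hydroxy-2-iodophenyl 4-methylbenzenesulfonate
Product: 12 4-formyl-2-iodo-3-(propan-2-yloxy)phenyl 4-methylbenzenesulfonate
Conditions: 2-iodopropane, K2CO3, DMF, 45 °C
Reagents that add atoms: 2-iodopropane, CC(C)I
Why: Williamson etherification of the remaining phenol installs the isopropyl group, which protects O2' through the fragment coupling and later supplies C2'' and both methyl groups of ring D.

Step 9
Reactants: 12 4-formyl-2-iodo-3-(propan-2-yloxy)phenyl 4-methylbenzenesulfonate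
Product: 13 2-iodo-4-(2-methoxyethenyl)-3-(propan-2-yloxy)phenyl 4-methylbenzenesulfonate (E/Z mixture)
Conditions: MeOCH2PPh3Cl, NaN(SiMe3)2, THF, 0 °C to rt
Reagents that add atoms: (methoxymethyl)triphenylphosphonium chloride, [Cl-].COC[P+](c1ccccc1)(c1ccccc1)c1ccccc1
Why: Wittig methoxymethylenation of the aldehyde gives the enol ether as a one-carbon homologation handle.

Step 10
Reactants: 13 2-iodo-4-(2-methoxyethenyl)-3-(propan-2-yloxy)phenyl 4-methylbenzenesulfonate
Product: 15 {3-iodo-2-(propan-2-yloxy)-4-[(4-methylbenzenesulfonyl)oxy]phenyl}acetic acid, via arylacetaldehyde 14 (not isolated)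
Conditions: 2 M HCl, THF, 50 °C; then NaClO2, NaH2PO4, 2-methyl-2-butene, t-BuOH/H2O, rt
Reagents that add atoms: water, O; sodium chlorite, [Na+].[O-]Cl=O
Why: Acid hydrolysis of the enol ether followed by Pinnick oxidation, telescoped because arylacetaldehydes self-condense, gives the arylacetic acid without touching tosylate, ether or iodide.

Step 11
Reactants: 15 {3-iodo-2-(propan-2-yloxy)-4-[(4-methylbenzenesulfonyl)oxy]phenyl}acetic acid
Product: 16 (4R)-4-benzyl-3-({3-iodo-2-(propan-2-yloxy)-4-[(4-methylbenzenesulfonyl)oxy]phenyl}acetyl)-1,3-oxazolidin-2-one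
Conditions: (R)-4-benzyl-2-oxazolidinone, DCC, DMAP (cat.), CH2Cl2, 0 °C to rt
Reagents that add atoms: (R)-4-benzyl-1,3-oxazolidin-2-one, O=C1N[C@H](Cc2ccccc2)CO1
Why: Carbodiimide-mediated (Steglich-type) N-acylation of the oxazolidinone installs the chiral auxiliary.

Step 12
Reactants: 16 (4R)-4-benzyl-3-({3-iodo-2-(propan-2-yloxy)-4-[(4-methylbenzenesulfonyl)oxy]phenyl}acetyl)-1,3-oxazolidin-2-one; 8 [2-(bromomethyl)-3,5-dimethoxy-4-(3-methylbut-2-en-1-yl)phenoxy]triisopropylsilane
Product: 18 4-[(2R)-1-[(4R)-4-benzyl-2-oxo-1,3-oxazolidin-3-yl]-3-{2,4-dimethoxy-3-(3-methylbut-2-en-1-yl)-6-[(triisopropylsilyl)oxy]phenyl}-1-oxopropan-2-yl]-2-iodo-3-(propan-2-yloxy)phenyl 4-methylbenzenesulfonate, via sodium Z-enolate 17 (not isolated)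
Conditions: NaN(SiMe3)2, THF, −78 °C; then 8, −78 to −40 °C
Reagents that add atoms: sodium bis(trimethylsilyl)amide, C[Si](C)(C)[N-][Si](C)(C)C.[Na+] (its sodium stays only in intermediate 17)
Why: Evans asymmetric alkylation, in which the chelated Z sodium enolate 17 is benzylated on the face opposite the C4 benzyl group of the (R)-auxiliary, sets the future C3 as R under auxiliary control, and the electron-rich benzylic bromide reacts at low temperature.

Step 13
Reactants: 18 the alkylated imide
Product: 19 4-[(2R)-1-{2,4-dimethoxy-3-(3-methylbut-2-en-1-yl)-6-[(triisopropylsilyl)oxy]phenyl}-3-hydroxypropan-2-yl]-2-iodo-3-(propan-2-yloxy)phenyl 4-methylbenzenesulfonate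
Conditions: LiBH4, MeOH (1 equiv), THF, 0 °C
Reagents that add atoms: none
Why: Reductive cleavage of the imide with LiBH4 frees the primary alcohol (future C2) and the auxiliary without epimerising the benzylic stereocentre or touching iodide, tosylate or silyl ether.

Step 14
Reactants: 19 the silyl-protected alcohol
Product: 20 4-{(2R)-1-hydroxy-3-[6-hydroxy-2,4-dimethoxy-3-(3-methylbut-2-en-1-yl)phenyl]propan-2-yl}-2-iodo-3-(propan-2-yloxy)phenyl 4-methylbenzenesulfonate
Conditions: Bu4NF, AcOH, THF, 0 °C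
Reagents that add atoms: none
Why: Buffered fluoride desilylation frees the ring A phenol and leaves the aryl tosylate intact.

Step 15
Reactants: 20 the phenol–alcohol
Product: 21 4-[(3R)-5,7-dimethoxy-6-(3-methylbut-2-en-1-yl)-3,4-dihydro-2H-chromen-3-yl]-2-iodo-3-(propan-2-yloxy)phenyl 4-methylbenzenesulfonate
Conditions: PPh3, DIAD, THF, 0 °C to rt
Reagents that add atoms: none
Why: Intramolecular Mitsunobu etherification closes ring C by 6-exo-tet attack of the phenol on the activated primary carbon, and the stereocentre is not involved.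

Step 16
Reactants: 21 the iodo-isoflavan
Product: 23 4-[(3R)-5,7-dimethoxy-6-(3-methylbut-2-en-1-yl)-3,4-dihydro-2H-chromen-3-yl]-2-ethynyl-3-(propan-2-yloxy)phenyl 4-methylbenzenesulfonate, via silylalkyne 22 (not isolated)
Conditions: Me3SiC≡CH, Pd(PPh3)2Cl2 (5 mol %), CuI (10 mol %), Et3N, THF, 60 °C; filter; then K2CO3 (20 mol %), MeOH/THF, rt
Reagents that add atoms: ethynyltrimethylsilane, C#C[Si](C)(C)C
Why: Sonogashira coupling of the aryl iodide and base-catalysed protodesilylation give the terminal alkyne, the aryl tosylate being inert to this palladium catalyst.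

Step 17
Reactants: 23 the ortho-ethynyl aryl isopropyl ether
Product: 24 8-[(3R)-5,7-dimethoxy-6-(3-methylbut-2-en-1-yl)-3,4-dihydro-2H-chromen-3-yl]-2,2-dimethyl-2H-chromen-5-yl 4-methylbenzenesulfonate
Conditions: [Au(XPhos)(NCMe)]SbF6 (5 mol %; XPhos = 2-dicyclohexylphosphino-2',4',6'-triisopropylbiphenyl), MeNO2, 100 °C, 0.02 M
Reagents that add atoms: none
Why: Proposed new method: the cationic monovalent gold centre binds the terminal alkyne and slips to the terminal carbon, so that the internal carbon C4'', electron-poor and stabilised by oxygen-rich ring B, accepts the hydride of the tertiary O–CH(CH3)2 methine through a six-membered transition state (1,5-hydride shift), leaving an aryl oxocarbenium ion next to a Z-alkenylgold; the closest known reaction type is the hydroalkylation of terminal alkynes by ether α-C–H bonds under PtI4 or cationic gold catalysis (hydride-transfer cyclisation of alkynyl ethers), together with the Lewis-acid internal-redox cyclisation of ortho-isopropoxy benzylidene malonates, neither of which has been shown for an aryl isopropyl ether paired with an ortho-ethynyl group. The gold-bearing carbon C3'' then attacks the oxocarbenium carbon C2'' with loss of gold, a 6-endo-trig closure in which both alkyne carbons and the C=O unit end up in the pyran ring, and the C3''=C4'' bond stays in place, so the 2,2-dimethyl-2H-chromene forms by a redox-neutral isomerisation. No stereocentre is created, and C3 of the isoflavan is remote and not enolisable, so its R configuration is untouched. Three selectivities are needed: the pyran must fuse to O2' and not O4', which is secured because only O2' carries a C–H donor while the O4' tosylate has no α-hydrogen and is too poor a nucleophile to form a benzofuran; the hydride must go to the internal alkyne carbon, which is secured by aryl stabilisation of positive charge there and by the 1,5 geometry; and the reversible 5-endo attack of the ether oxygen on the alkyne must stay unproductive, which is secured by the non-nucleophilic SbF6 counter-ion and base-free medium that give the oxonium ion no way to lose its isopropyl group. The isopropoxy group, flanked by two ortho substituents, is twisted out of the ring plane, which frees the oxygen lone pair to stabilise the oxocarbenium ion and holds the methine hydrogen over the alkyne.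

Step 18
Reactants: 24 the 4'-tosylate of Kanzonol I
Product: 25 Kanzonol I, 8-[(3R)-5,7-dimethoxy-6-(3-methylbut-2-en-1-yl)-3,4-dihydro-2H-chromen-3-yl]-2,2-dimethyl-2H-chromen-5-ol
Conditions: KOH, MeOH/THF, 60 °C; then 1 M HCl
Reagents that add atoms: none
Why: Alkaline hydrolysis of the aryl sulfonate (S–O cleavage) frees the 4'-phenol, and the chromene, prenyl group, methyl ethers and the non-acidic C3 stereocentre tolerate hydroxide.

**Compound list**
1 | 2-hydroxy-4,6-dimethoxybenzaldehyde | COc1cc(O)c(C=O)c(OC)c1 | starting material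
2 | 2,4-dimethoxy-6-[(3-methylbut-2-en-1-yl)oxy]benzaldehyde | COc1cc(OCC=C(C)C)c(C=O)c(OC)c1 | intermediate
3 | 2,4-dimethoxy-5-(2-methylbut-3-en-2-yl)-6-oxocyclohexa-1,3-diene-1-carbaldehyde (ortho-dienone) | O=CC1=C(OC)C=C(OC)C(C1=O)C(C)(C)C=C | intermediate (not isolated)
4 | 2,4-dimethoxy-3-(3-methylbut-2-en-1-yl)-6-oxocyclohexa-1,4-diene-1-carbaldehyde (para-dienone) | O=CC1=C(OC)C(CC=C(C)C)C(OC)=CC1=O | intermediate (not isolated)
5 | 6-hydroxy-2,4-dimethoxy-3-(3-methylbut-2-en-1-yl)benzaldehyde | COc1cc(O)c(C=O)c(OC)c1CC=C(C)C | intermediate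
6 | 2,4-dimethoxy-3-(3-methylbut-2-en-1-yl)-6-[(triisopropylsilyl)oxy]benzaldehyde | COc1cc(O[Si](C(C)C)(C(C)C)C(C)C)c(C=O)c(OC)c1CC=C(C)C | intermediate
7 | {2,4-dimethoxy-3-(3-methylbut-2-en-1-yl)-6-[(triisopropylsilyl)oxy]phenyl}methanol | COc1cc(O[Si](C(C)C)(C(C)C)C(C)C)c(CO)c(OC)c1CC=C(C)C | intermediate
8 | [2-(bromomethyl)-3,5-dimethoxy-4-(3-methylbut-2-en-1-yl)phenoxy]triisopropylsilane | COc1cc(O[Si](C(C)C)(C(C)C)C(C)C)c(CBr)c(OC)c1CC=C(C)C | intermediate
9 | 2-iodobenzene-1,3-diol | Oc1cccc(O)c1I | starting material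
10 | 3-hydroxy-2-iodophenyl 4-methylbenzenesulfonate | Cc1ccc(cc1)S(=O)(=O)Oc1cccc(O)c1I | intermediate
11 | 4-formyl-3-hydroxy-2-iodophenyl 4-methylbenzenesulfonate | Cc1ccc(cc1)S(=O)(=O)Oc1ccc(C=O)c(O)c1I | intermediate
12 | 4-formyl-2-iodo-3-(propan-2-yloxy)phenyl 4-methylbenzenesulfonate | Cc1ccc(cc1)S(=O)(=O)Oc1ccc(C=O)c(OC(C)C)c1I | intermediate
13 | 2-iodo-4-(2-methoxyethenyl)-3-(propan-2-yloxy)phenyl 4-methylbenzenesulfonate (E/Z mixture) | Cc1ccc(cc1)S(=O)(=O)Oc1ccc(C=COC)c(OC(C)C)c1I | intermediate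
14 | 2-iodo-4-(2-oxoethyl)-3-(propan-2-yloxy)phenyl 4-methylbenzenesulfonate | Cc1ccc(cc1)S(=O)(=O)Oc1ccc(CC=O)c(OC(C)C)c1I | intermediate (not isolated)
15 | {3-iodo-2-(propan-2-yloxy)-4-[(4-methylbenzenesulfonyl)oxy]phenyl}acetic acid | Cc1ccc(cc1)S(=O)(=O)Oc1ccc(CC(=O)O)c(OC(C)C)c1I | intermediate
16 | (4R)-4-benzyl-3-({3-iodo-2-(propan-2-yloxy)-4-[(4-methylbenzenesulfonyl)oxy]phenyl}acetyl)-1,3-oxazolidin-2-one | Cc1ccc(cc1)S(=O)(=O)Oc1ccc(CC(=O)N2C(=O)OC[C@H]2Cc2ccccc2)c(OC(C)C)c1I | intermediate
17 | sodium (Z)-enolate of 16 | [Na+].[O-]/C(=C\c1ccc(OS(=O)(=O)c2ccc(C)cc2)c(I)c1OC(C)C)N1C(=O)OC[C@H]1Cc1ccccc1 | intermediate (not isolated)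
18 | 4-[(2R)-1-[(4R)-4-benzyl-2-oxo-1,3-oxazolidin-3-yl]-3-{2,4-dimethoxy-3-(3-methylbut-2-en-1-yl)-6-[(triisopropylsilyl)oxy]phenyl}-1-oxopropan-2-yl]-2-iodo-3-(propan-2-yloxy)phenyl 4-methylbenzenesulfonate | COc1cc(O[Si](C(C)C)(C(C)C)C(C)C)c(c(OC)c1CC=C(C)C)C[C@H](c1ccc(OS(=O)(=O)c2ccc(C)cc2)c(I)c1OC(C)C)C(=O)N1C(=O)OC[C@H]1Cc1ccccc1 | intermediate
19 | 4-[(2R)-1-{2,4-dimethoxy-3-(3-methylbut-2-en-1-yl)-6-[(triisopropylsilyl)oxy]phenyl}-3-hydroxypropan-2-yl]-2-iodo-3-(propan-2-yloxy)phenyl 4-methylbenzenesulfonate | COc1cc(O[Si](C(C)C)(C(C)C)C(C)C)c(c(OC)c1CC=C(C)C)C[C@H](c1ccc(OS(=O)(=O)c2ccc(C)cc2)c(I)c1OC(C)C)CO | intermediate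
20 | 4-{(2R)-1-hydroxy-3-[6-hydroxy-2,4-dimethoxy-3-(3-methylbut-2-en-1-yl)phenyl]propan-2-yl}-2-iodo-3-(propan-2-yloxy)phenyl 4-methylbenzenesulfonate | COc1cc(O)c(c(OC)c1CC=C(C)C)C[C@H](c1ccc(OS(=O)(=O)c2ccc(C)cc2)c(I)c1OC(C)C)CO | intermediate
21 | 4-[(3R)-5,7-dimethoxy-6-(3-methylbut-2-en-1-yl)-3,4-dihydro-2H-chromen-3-yl]-2-iodo-3-(propan-2-yloxy)phenyl 4-methylbenzenesulfonate | COc1cc2c(c(OC)c1CC=C(C)C)C[C@H](c1ccc(OS(=O)(=O)c3ccc(C)cc3)c(I)c1OC(C)C)CO2 | intermediate
22 | 4-[(3R)-5,7-dimethoxy-6-(3-methylbut-2-en-1-yl)-3,4-dihydro-2H-chromen-3-yl]-3-(propan-2-yloxy)-2-[(trimethylsilyl)ethynyl]phenyl 4-methylbenzenesulfonate | COc1cc2c(c(OC)c1CC=C(C)C)C[C@H](c1ccc(OS(=O)(=O)c3ccc(C)cc3)c(C#C[Si](C)(C)C)c1OC(C)C)CO2 | intermediate (not isolated)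
23 | 4-[(3R)-5,7-dimethoxy-6-(3-methylbut-2-en-1-yl)-3,4-dihydro-2H-chromen-3-yl]-2-ethynyl-3-(propan-2-yloxy)phenyl 4-methylbenzenesulfonate | COc1cc2c(c(OC)c1CC=C(C)C)C[C@H](c1ccc(OS(=O)(=O)c3ccc(C)cc3)c(C#C)c1OC(C)C)CO2 | intermediate
24 | 8-[(3R)-5,7-dimethoxy-6-(3-methylbut-2-en-1-yl)-3,4-dihydro-2H-chromen-3-yl]-2,2-dimethyl-2H-chromen-5-yl 4-methylbenzenesulfonate | COc1cc2c(c(OC)c1CC=C(C)C)C[C@H](c1ccc(OS(=O)(=O)c3ccc(C)cc3)c4c1OC(C)(C)C=C4)CO2 | intermediate
25 | Kanzonol I, 8-[(3R)-5,7-dimethoxy-6-(3-methylbut-2-en-1-yl)-3,4-dihydro-2H-chromen-3-yl]-2,2-dimethyl-2H-chromen-5-ol | COc1cc2c(c(OC)c1CC=C(C)C)C[C@H](c1ccc(O)c3c1OC(C)(C)C=C3)CO2 | target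

**Step count and risks**

Total steps: 18. Longest linear sequence: 13 (steps 6–11, then 12–18, from 2-iodoresorcinol); the ring A branch (steps 1–5) joins at step 12.

Steps most likely to fail:

1. Step 17 (proposed new method). The ether oxygen may add to the gold-bound alkyne faster than hydride is transferred, and the oxonium ion may then lose its isopropyl group (benzofuran formation); or the hydride shift from the aryl ether may be so slow that the electron-rich alkyne is hydrated or oligomerised first. The fallback uses known reactions and a different bond set; it sets out from 21 and comes back at 24. BCl3 in CH2Cl2 at −78 °C should cleave the isopropyl ether selectively over the methyl ethers to give the 2'-hydroxy-3'-iodo isoflavan F1. A Heck reaction of F1 with 2-methylbut-3-en-2-ol (Pd(OAc)2, P(o-tol)3, Et3N, MeCN, 80 °C) should give the (E)-tertiary allylic alcohol F2. Pyridinium p-toluenesulfonate in toluene at 80 °C should then ionise the tertiary alcohol of F2 and let the 2'-phenol oxygen close ring D at C2'' with loss of water, which gives 24.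

2. Step 12. Bromide 8 may ionise and alkylate its own ring A (oligomerisation) or be lost on handling before the enolate captures it, and a slow alkylation leaves time for enolate decomposition or epimerisation of 18. The fallback sets out from 7 and 16 and comes back at 18. Acetylation of 7 (Ac2O, pyridine, DMAP) gives the bench-stable benzylic acetate F3. Imide 16 is converted with TiCl4 and i-Pr2NEt (CH2Cl2, −78 °C) into the chlorotitanium enolate F4. On addition of F3 the Lewis acid ionises the acetate and the enolate captures the stabilised benzylic cation in an SN1-type alkylation, with the same facial bias from the auxiliary, to give 18.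

3. Step 2. The ortho-dienone may enolise before the Cope shift (giving the ortho reverse-prenyl phenol, which can then cyclise onto the phenol), or the ether may fragment to the phenol at 200 °C. The fallback sets out from 1 and comes back at 6. Silylation of 1 (TIPSOTf, 2,6-lutidine, CH2Cl2) gives the silyl ether F5. N-Bromosuccinimide in MeCN at 0 °C should brominate the carbon between the two methoxy groups (para to the silyloxy group, the other free carbon being shielded by the triisopropylsilyl group) to give the bromide F6. Stille coupling of F6 with tributyl(3-methylbut-2-en-1-yl)stannane (Pd(PPh3)4, DMF, 100 °C) gives 6.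

**Further compounds**
F1 | step 17 | 4-[(3R)-5,7-dimethoxy-6-(3-methylbut-2-en-1-yl)-3,4-dihydro-2H-chromen-3-yl]-3-hydroxy-2-iodophenyl 4-methylbenzenesulfonate | COc1cc2c(c(OC)c1CC=C(C)C)C[C@H](c1ccc(OS(=O)(=O)c3ccc(C)cc3)c(I)c1O)CO2
F2 | step 17 | 4-[(3R)-5,7-dimethoxy-6-(3-methylbut-2-en-1-yl)-3,4-dihydro-2H-chromen-3-yl]-3-hydroxy-2-[(1E)-3-hydroxy-3-methylbut-1-en-1-yl]phenyl 4-methylbenzenesulfonate | COc1cc2c(c(OC)c1CC=C(C)C)C[C@H](c1ccc(OS(=O)(=O)c3ccc(C)cc3)c(/C=C/C(C)(C)O)c1O)CO2
F3 | step 12 | {2,4-dimethoxy-3-(3-methylbut-2-en-1-yl)-6-[(triisopropylsilyl)oxy]phenyl}methyl acetate | COc1cc(O[Si](C(C)C)(C(C)C)C(C)C)c(COC(C)=O)c(OC)c1CC=C(C)C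
F4 | step 12 | trichlorotitanium (Z)-enolate of 16 | Cl[Ti](Cl)(Cl)O/C(=C\c1ccc(OS(=O)(=O)c2ccc(C)cc2)c(I)c1OC(C)C)N1C(=O)OC[C@H]1Cc1ccccc1
F5 | step 2 | 2,4-dimethoxy-6-[(triisopropylsilyl)oxy]benzaldehyde | COc1cc(O[Si](C(C)C)(C(C)C)C(C)C)c(C=O)c(OC)c1
F6 | step 2 | 3-bromo-2,4-dimethoxy-6-[(triisopropylsilyl)oxy]benzaldehyde | COc1cc(O[Si](C(C)C)(C(C)C)C(C)C)c(C=O)c(OC)c1Br
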